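Numbering: abietane numbering is used for all tricyclic compounds (ring A: C1–C5 and C10; ring B: C5–C10; arene: C8, C9, C11–C14; side chain C15–C17; C18 and C19 on C4; C20 on C10). The extra bridge carbon bonded to C7 in 28–31 is called C21. The bicyclic ring A building blocks 6–12 carry naphthalene numbering; their C4a is C5 of the abietane.

## Analysis of the target

Compound 36 is a 16-acetoxy derivative of the carnosol skeleton. It is an abieta-8,11,13-triene in which ring A (gem-dimethyl at C4) is trans-fused to ring B, the arene carries a catechol at C11/C12, and C20 on C10 is tied back to C7 as a δ-lactone. Ring B and the lactone bridge (C20, O) form a 2-oxabicyclo[2.2.2]octane with bridgeheads C7 and C10, whose third bridge is the arene bond C8–C9. There are four stereocentres: C5 (S), C7 (S) and C10 (R) in the ring system and C15 (S) in the side chain. Within the ring system only one relationship is free, H-5 anti to C20; C7–O must be cis to C20 because both belong to the bridge. C15 is insulated from the ring stereocentres by the arene and has to be controlled on its own. Sensitive points are the air-sensitive catechol, the benzylic lactone C7–O bond (para to the C12 oxygen, ionisable in acid and open to hydrogenolysis), the primary acetate next to two phenols, and the benzylic C15–H. The hard part is the quaternary benzylic C10, crowded between C1, C5, C20 and the arene carbon C9 next to the C11 oxygen, together with the trans ring fusion. The strategy rests on C8 and C9 being bonded to the two bridgeheads C7 and C10: a benzo-fused bicyclo[2.2.2]octene is the Diels–Alder adduct of an aryne (C8≡C9) with a cyclohexa-1,3-diene. The lactone bridge can therefore be carried as a two-carbon silyl enol ether bridge from a 2-silyloxydiene fused to ring A at C5–C10, with the C11 oxygen placed to polarise the aryne.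

## Retrosynthetic reasoning

**36 back to 33.** Only heteroatom bonds are cut here: the two phenolic O–CH3 bonds (36 from 35), the acetate C–O bond (35 from 34) and the O–Si bond (34 from 33). The catechol would not survive aryllithium chemistry, ozonolysis or tetravalent lead, and an acetate would not survive the organolithium steps, so both appear at the very end. The forward steps must free C16–OH without opening the lactone, acetylate the only hydroxyl then present, and cleave two aryl methyl ethers beside an acetate. The C16 oxygen travels as a tert-butyldiphenylsilyl ether because it has to outlast an acidic step on the way to 33.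

**33 back to 30.** The lactone is taken back to lactol 32 and then the C7–O bond is cut, giving aldehyde acid 30, in which C7 carries a carboxyl carbon (C21) instead of oxygen and C20 is an aldehyde. C7 is benzylic and para to the C12 methoxy group, so oxidative loss of the carboxyl gives a stabilised cation at the carbon that must bear oxygen. The only oxygen that can bridge to it sits on C20 on the same face, so the forward reaction need not control C7. C20 is kept at the aldehyde level because a C20 acid would itself be a benzylic acid and would compete in the decarboxylation.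

**30 back to 28.** C20 and C21 are joined again as a double bond, which gives silyl enol ether 28. This is the only isolated electron-rich alkene of 28. Because one of its carbons bears the silyloxy group, ozonolysis delivers the two carbons at different oxidation levels, aldehyde at C20 and acid at C21, with no extra differentiation. What is gained is a purely carbocyclic benzobicyclo[2.2.2]octadiene.

**28 back to 12 and 27.** The bonds C7–C8 and C9–C10 are cut together, which leads to the ring A silyloxydiene 12 and aryne 27, the latter generated from iodoaryl triflate 25. No other cut removes ring B, the quaternary centre and both aryl bonds at once while leaving two fragments of similar size. The crowded C9–C10 bond is made with the most reactive 2π partner available. The forward reaction has to bond C7 to C8 (not C9), attack the diene face of H-5, and prefer [4+2] over ene and [2+2] pathways; the only stereochemical input is C5 of 12.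

**12 back to 1 and 2.** The O–Si bond of 12 is cut to the enantiopure octalone 10; kinetic enolisation on the CH2 side is needed so that the γ-hydrogen at C5 is not touched. Octalone 10 is traced through alcohol 9, acetate 8 and racemic alcohol 7 to racemic octalone 6, because C5 is epimerisable during any base-mediated annulation and is therefore fixed after the ring is made. A lipase-mediated acylation reads the carbinol centre, which is tied to C5 by a diastereoselective reduction. Octalone 6 is cut at C10=C–H (aldol) and at the C5–C6 bond (Michael) to enone 1 and silyl enone 2; conjugate methylation of 1 installs the gem-dimethyl group and gives the enolate on the correct side.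

**25 back to 13 and 14.** The triflate S–O and the C8–I bond are cut to iodophenol 24 and phenol 23; iodination has only one activated, unhindered site, ortho to the hydroxyl. The C9–O bond of 23 is cut to arene 20, since C9 is the only position next to a methoxy group that carries hydrogen and is therefore the single site for directed metalation. Arene 20 goes back through alcohol 19 to imide 18, and the C15–CH3 bond is cut to imide 16, made from acid 13 and auxiliary 14. The auxiliary sets C15 independently of everything else, which the insulated position of C15 requires.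

## Alternatives that were turned down

Alternative 1: Both ring A and ring B are disconnected (C5–C10 and C6–C7) across an intramolecular Diels–Alder reaction. The ortho-formyl arylacetic acid A2 carries the C1–C6 chain on C10, ending in the C5=C6 vinyl group on the gem-dimethyl carbon C4. On heating with a dehydrating agent it would close to the 2-benzopyran-3-one A3, whose diene termini C10 and C7 add to the tethered alkene to give A1, the 11,12-di-O-methyl ether of the target (the same compound as 35).
- For: rings A and B, C5, C7, C10 and the lactone bridge at its final oxidation level arise in one step. On step economy this alternative is stronger than the chosen route, since A1 is one step from 36 and no bridge has to be exchanged.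
- Against: A3 is flat, and its only stereocentre, C15, lies beyond the arene. Neither diene face is preferred, so the C5/C7/C10 triad would form in both absolute senses, giving two diastereomers of A1 that differ only in a remote relationship. The trans ring fusion depends on an exo/endo choice of a four-atom tether with no strong bias. The dienophile is an unactivated vinyl group whose neopentylic inner carbon must bond to the substituted terminus C10, in a thermal reaction of a diene that can also dimerise.
- Comparison: the chosen strategy gives up the direct lactone but takes absolute control from C5 of 12 and uses an aryne for the crowded C9–C10 bond.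

Alternative 2: C5–C10 is disconnected by a sigmatropic shift. The 3-isochromanone A5 has the lactone oxygen and a 3,3-dimethylpenta-1,4-dienyl group on C7. After enolisation and O-silylation across C10–C20, an Ireland–Claisen [3,3] shift forms C10–C5 while O–C7 breaks. The lactone contracts to carbocyclic ring B and gives acid A4 with a C6=C7 styrene, C20 as carboxyl, and an allyl and a vinyl group for later closure of ring A by metathesis.
- For: the C7 carbinol centre of A5 relays its configuration to both C5 and C10 through a cyclic transition state. This intramolecular control of the quaternary centre is probably more dependable than the facial selectivity of an intermolecular cycloaddition, so on this point the alternative is as strong or stronger. C20 emerges at the right oxidation level, and the styrene is a direct handle for re-forming C7–O.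
- Against: the shift must pass through a boat-like transition state inside the lactone ring while the benzylic, allylic C7–O bond is prone to ionise. Ring A is still missing; it must be closed between an allyl group and a neopentylic vinyl group and then reduced without touching the styrene. A5 needs its own enantioselective synthesis including C10 allylation, so the step count to 36 is clearly higher.
- Comparison: the chosen route offers convergence instead; ring A arrives complete, and the two halves are joined in the step that makes ring B.

Alternative 3: Ring A is disconnected (C1–C10 and C4=C5) by a Robinson annulation on the β-keto ester A7, a 2-tetralone 1-carboxylate. Under a chiral amine–thiourea catalyst, C10 of A7 would add to but-3-en-2-one A8, and the methyl ketone would then condense with the C5 ketone to give the tricyclic enone ester A6, with quaternary C10 (C20 as ester) set catalytically.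
- For: the hardest centre is made by asymmetric catalysis without a resolution. On this point the alternative is stronger than the chosen route, which discards half of the octalone; A6 is reached in very few steps.
- Against: A6 lacks both C4 methyl groups and carries a C3 ketone that must be removed. Its alkene must be moved and reduced so that H-5 ends up trans to the C20 ester, a reduction with no inherent bias for the trans product next to an axial ester and a gem-dimethyl group. C7 is still a methylene that must be oxidised and lactonised. A7 is an oxidation-prone β-keto ester.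
- Comparison: the chosen strategy brings the gem-dimethyl group and C5 in with the diene, lets C5 dictate C10 and C7, and leaves only the exchange of the bridge after the key step.

Key step: step 14

Assumption: the lipase in step 3 is taken to acylate the (R)-carbinol, its usual preference for cyclohex-2-en-1-ols; should it acylate the (S)-carbinol, the unreacted alcohol is the material carried on and step 4 falls away.

## Route

Step 1
Reactants: 1 3-methylcyclohex-2-en-1-one; 2 3-(trimethylsilyl)but-3-en-2-one
Product: 6 rac-5,5-dimethyl-4,4a,5,6,7,8-hexahydronaphthalen-2(3H)-one, via lithium enolate 3 (not isolated), via silyl diketone 4 (not isolated), via diketone 5 (not isolated)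
Conditions: Me2CuLi (from MeLi and CuI), Et2O, 0 °C; then 2, −78 → −20 °C; then KOH, MeOH–H2O, reflux
Reagents that add atoms: lithium dimethylcuprate, [Li+].C[Cu-]C
Why: Conjugate methylation gives enolate 3 regiospecifically on the gem-dimethyl side; the α-silyl vinyl ketone traps it in a Michael addition without proton transfer or polymerisation, and hydroxide then removes silicon and effects the aldol condensation (Robinson annulation). The ring-fusion centre (abietane C5) forms racemic.

Step 2
Reactants: 6 rac-5,5-dimethyl-4,4a,5,6,7,8-hexahydronaphthalen-2(3H)-one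
Product: 7 rac-(2R*,4aS*)-5,5-dimethyl-2,3,4,4a,5,6,7,8-octahydronaphthalen-2-ol
Conditions: NaBH4, CeCl3·7H2O, MeOH, −40 → 0 °C; chromatography to remove the minor trans alcohol
Reagents that add atoms: none
Why: Luche 1,2-reduction; axial hydride delivery should give the pseudo-equatorial alcohol with OH cis to H-4a, so that the carbinol configuration reports on the ring-fusion centre. The trans isomer is removed because it would erode the enantiomeric purity after re-oxidation.

Step 3
Reactants: 7 rac-(2R*,4aS*)-5,5-dimethyl-2,3,4,4a,5,6,7,8-octahydronaphthalen-2-ol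
Product: 8 (2R,4aS)-5,5-dimethyl-2,3,4,4a,5,6,7,8-octahydronaphthalen-2-yl acetate
Conditions: Burkholderia cepacia lipase (immobilised), vinyl acetate, t-BuOMe, 30 °C, stopped short of half conversion; chromatography
Reagents that add atoms: vinyl acetate, CC(=O)OC=C
Why: Lipase-catalysed kinetic resolution by irreversible transesterification; the enzyme should acylate the (R)-carbinol, with the alkene side acting as the large substituent, and in the cis alcohol that carbinol belongs to the (4aS) enantiomer. The (2S,4aR) half of 7 stays as alcohol and is separated.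

Step 4
Reactants: 8 (2R,4aS)-5,5-dimethyl-2,3,4,4a,5,6,7,8-octahydronaphthalen-2-yl acetate
Product: 9 (2R,4aS)-5,5-dimethyl-2,3,4,4a,5,6,7,8-octahydronaphthalen-2-ol
Conditions: K2CO3, MeOH, 0 °C → rt
Reagents that add atoms: none
Why: Mild ester methanolysis; no stereocentre is at risk because the molecule has no carbonyl group.

Step 5
Reactants: 9 (2R,4aS)-5,5-dimethyl-2,3,4,4a,5,6,7,8-octahydronaphthalen-2-ol
Product: 10 (4aS)-5,5-dimethyl-4,4a,5,6,7,8-hexahydronaphthalen-2(3H)-one
Conditions: MnO2, CH2Cl2, rt
Reagents that add atoms: none
Why: Neutral allylic oxidation with MnO2; without base or acid the γ-hydrogen at C4a is not exchanged, so the stereocentre should be kept.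

Step 6
Reactants: 10 (4aS)-5,5-dimethyl-4,4a,5,6,7,8-hexahydronaphthalen-2(3H)-one
Product: 12 tert-butyl{[(4aS)-5,5-dimethyl-4,4a,5,6,7,8-hexahydronaphthalen-2-yl]oxy}dimethylsilane, via lithium dienolate 11 (not isolated)
Conditions: LDA, THF, −78 °C; then TBSCl, DMPU, −78 → 0 °C
Reagents that add atoms: tert-butyl(chloro)dimethylsilane, CC(C)(C)[Si](C)(C)Cl
Why: Kinetic deprotonation of the enone at the α′-methylene gives the cross-conjugated dienolate, which is O-silylated to the homoannular 2-silyloxy-1,3-diene. The γ-hydrogen at C4a is not removed under these conditions, so the stereocentre is untouched.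

Step 7
Reactants: 13 2,3-dimethoxyphenylacetic acid; 14 (4S)-4-benzyl-1,3-oxazolidin-2-one
Product: 16 (4S)-4-benzyl-3-[2-(2,3-dimethoxyphenyl)acetyl]-1,3-oxazolidin-2-one, via mixed pivalic anhydride 15 (not isolated)
Conditions: t-BuCOCl, Et3N, THF, −20 °C; then 14, LiCl, rt
Reagents that add atoms: none
Why: N-Acylation of the oxazolidinone through the mixed anhydride, activated by LiCl; the hindered pivaloyl carbonyl is not attacked.

Step 8
Reactants: 16 (4S)-4-benzyl-3-[2-(2,3-dimethoxyphenyl)acetyl]-1,3-oxazolidin-2-one
Product: 18 (4S)-4-benzyl-3-[(2S)-2-(2,3-dimethoxyphenyl)propanoyl]-1,3-oxazolidin-2-one, via sodium enolate 17 (not isolated)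
Conditions: NaHMDS, THF, −78 °C; then MeI, −78 → −40 °C
Reagents that add atoms: iodomethane, CI
Why: Evans alkylation; the chelated Z-enolate is methylated on the face opposite the benzyl group, which with the (4S) auxiliary gives the (2S)-2-arylpropanoyl unit (C15).

Step 9
Reactants: 18 (4S)-4-benzyl-3-[(2S)-2-(2,3-dimethoxyphenyl)propanoyl]-1,3-oxazolidin-2-one
Product: 19 (2S)-2-(2,3-dimethoxyphenyl)propan-1-ol
Conditions: LiBH4, MeOH (1 equiv), Et2O–THF, 0 °C
Reagents that add atoms: none
Why: Reductive removal of the auxiliary with a non-basic hydride, which should not epimerise the α-aryl centre; the auxiliary is recovered.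

Step 10
Reactants: 19 (2S)-2-(2,3-dimethoxyphenyl)propan-1-ol
Product: 20 tert-butyl{[(2S)-2-(2,3-dimethoxyphenyl)propyl]oxy}diphenylsilane
Conditions: TBDPSCl, imidazole, DMF, rt
Reagents that add atoms: tert-butyl(chloro)diphenylsilane, CC(C)(C)[Si](Cl)(c1ccccc1)c1ccccc1
Why: Standard silylation of a primary alcohol; the bulky silyl ether is chosen to tolerate organolithium reagents at low temperature and the aqueous acid of step 16.

Step 11
Reactants: 20 tert-butyl{[(2S)-2-(2,3-dimethoxyphenyl)propyl]oxy}diphenylsilane
Product: 23 4-[(2S)-1-{[tert-butyl(diphenyl)silyl]oxy}propan-2-yl]-2,3-dimethoxyphenol, via aryllithium 21 (not isolated), via lithium arylborate 22 (not isolated)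
Conditions: n-BuLi, TMEDA, Et2O, 0 °C → rt; then B(OMe)3, −78 °C → rt; then 30% H2O2, aq NaOH, 0 °C
Reagents that add atoms: hydrogen peroxide, OO (trimethyl borate, COB(OC)OC, enters 22 only)
Why: Directed ortho-metalation; C9 is the only ring position that has a hydrogen next to a methoxy group, so lithiation should be regiospecific. Boration and oxidative 1,2-aryl shift turn the C–Li bond into the phenol.

Step 12
Reactants: 23 4-[(2S)-1-{[tert-butyl(diphenyl)silyl]oxy}propan-2-yl]-2,3-dimethoxyphenol
Product: 24 4-[(2S)-1-{[tert-butyl(diphenyl)silyl]oxy}propan-2-yl]-6-iodo-2,3-dimethoxyphenol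
Conditions: NIS, DMF, 0 °C, dark
Reagents that add atoms: N-iodosuccinimide, O=C1CCC(=O)N1I
Why: Electrophilic iodination of a phenol; C8 is ortho to the hydroxyl, para to the C12 methoxy group and unhindered, whereas the other free position (C14) is meta to the hydroxyl and flanked by the branched side chain.

Step 13
Reactants: 24 4-[(2S)-1-{[tert-butyl(diphenyl)silyl]oxy}propan-2-yl]-6-iodo-2,3-dimethoxyphenol
Product: 25 4-[(2S)-1-{[tert-butyl(diphenyl)silyl]oxy}propan-2-yl]-6-iodo-2,3-dimethoxyphenyl trifluoromethanesulfonate
Conditions: Tf2O, pyridine, CH2Cl2, 0 °C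
Reagents that add atoms: trifluoromethanesulfonic anhydride, O=S(=O)(OS(=O)(=O)C(F)(F)F)C(F)(F)F
Why: O-Sulfonylation of the phenol gives the 2-iodoaryl triflate, a precursor that releases an aryne on halogen–metal exchange.

Step 14
Reactants: 12 tert-butyl{[(4aS)-5,5-dimethyl-4,4a,5,6,7,8-hexahydronaphthalen-2-yl]oxy}dimethylsilane; 25 4-[(2S)-1-{[tert-butyl(diphenyl)silyl]oxy}propan-2-yl]-6-iodo-2,3-dimethoxyphenyl trifluoromethanesulfonate
Product: 28 benzobicyclo[2.2.2]octadiene adduct (C7 and C10 bridged by C21(OTBS)=C20H; 11,12-dimethoxy; 16-OTBDPS; C5, C7 and C10 as in 36), via lithioaryl triflate 26 (not isolated), via aryne 27 (not isolated)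
Conditions: 12 (1.5 equiv), 25, THF, −78 °C; n-BuLi (1.05 equiv), slow addition, −78 → −40 °C
Reagents that add atoms: none
Why: Iodine–lithium exchange at C8 of 25 is faster than attack on the triflate or the silyl ethers, and 26 loses lithium triflate at −78 °C to release aryne 27 in the presence of the diene. The closest known reaction type is the Diels–Alder reaction of arynes with 2-silyloxycyclohexa-1,3-dienes to benzobicyclo[2.2.2]octadienes. The addition should be concerted but asynchronous: the nucleophilic enol ether terminus C7 of 12 bonds to C8, the more electrophilic aryne carbon remote from the C11 methoxy group, and the charge developing at C9 is stabilised inductively by that oxygen before C9 closes on C10. Ring B is thereby closed as a six-membered ring by a suprafacial [4+2] addition across the homoannular diene; in the stepwise limit this is a 6-endo closure of the C9 aryl anion onto C10 of the silyloxyallyl cation. C10 is set by the diene face that is attacked: the axial C4 methyl group lies over the β-face of C10, so the aryne should arrive on the α-face, the face of H-5, which puts H-5 anti to the new bridge carbon C20. C7 is a bridgehead and follows from C10 without a choice. The step needs regioselectivity (C7 to C8), secured by the matched polarisation of silyloxydiene and methoxy-aryne, and facial selectivity, secured by the gem-dimethyl group next to enantiopure C5. It also needs periselectivity over the ene reaction and the [2+2] addition to the enol ether, which the locked s-cis diene favours.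

Step 15
Reactants: 28 benzobicyclo[2.2.2]octadiene adduct
Product: 30 aldehyde acid (C20 aldehyde on C10, C21 carboxylic acid on C7, cis on ring B; 11,12-dimethoxy; 16-OTBDPS), via silyl ester hydroperoxide 29 (not isolated)
Conditions: O3, CH2Cl2–MeOH, Sudan Red 7B as end-point indicator, −78 °C; then Me2S, −78 °C → rt; aqueous work-up at pH 4
Reagents that add atoms: ozone, [O-][O+]=O (methanol, CO, enters 29 only)
Why: Ozonolysis of a silyl enol ether to an oxo acid; ozone attacks only the electron-rich enol ether, the primary ozonide fragments to the C21 silyl ester and a C20 carbonyl oxide that methanol traps, Me2S reduces the hydroperoxide and the silyl ester hydrolyses on work-up. C5, C7 and C10 are not touched.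

Step 16
Reactants: 30 aldehyde acid
Product: 32 lactol (7,20-epoxy-20-hydroxy compound, anomeric mixture at C20; 11,12-dimethoxy; 16-OTBDPS), via C7 acetates 31 (not isolated)
Conditions: Pb(OAc)4, KOAc, AcOH–PhH, 70 °C; then 1 M aq HCl, THF, 25–40 °C
Reagents that add atoms: water, O (lead tetraacetate, CC(=O)O[Pb](OC(C)=O)(OC(C)=O)OC(C)=O, supplies the acetate of 31 only)
Why: Oxidative decarboxylation of an α-aryl carboxylic acid by tetravalent lead gives the C7 cation, stabilised by the para C12 methoxy group, which acetate captures (31, both C7 epimers). In aqueous acid the benzylic acetates ionise reversibly and the C20 aldehyde hydrate on the β-face closes the bridge, so either acetate and any C6=C7 elimination product should converge on 32. C7 is fixed by the geometry of the bridge; the anomeric C20 centre disappears in step 17.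

Step 17
Reactants: 32 lactol
Product: 33 11,12-di-O-methyl-16-O-(tert-butyldiphenylsilyl) lactone (20,7-olide)
Conditions: Dess–Martin periodinane, NaHCO3, CH2Cl2, rt
Reagents that add atoms: none
Why: Oxidation of a lactol to the lactone with a buffered hypervalent iodine reagent, which leaves the electron-rich arene and the silyl ether alone.

Step 18
Reactants: 33 silyl ether lactone
Product: 34 16-hydroxy-11,12-dimethoxy lactone
Conditions: HF·pyridine, pyridine, THF, 0 °C → rt
Reagents that add atoms: none
Why: Fluoride cleavage of the silyl ether under buffered, non-basic conditions, so the lactone is not opened.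

Step 19
Reactants: 34 16-hydroxy-11,12-dimethoxy lactone
Product: 35 16-acetoxy-11,12-dimethoxy lactone (11,12-di-O-methyl ether of 36)
Conditions: Ac2O, pyridine, DMAP (cat.), CH2Cl2, 0 °C
Reagents that add atoms: acetic anhydride, CC(=O)OC(C)=O
Why: Acylation of the only free hydroxyl; with both phenols still methylated there is no chemoselectivity issue.

Step 20
Reactants: 35 16-acetoxy-11,12-dimethoxy lactone
Product: 36 (5S,7S,10R,15S)-16-acetoxy-11,12-dihydroxyabieta-8,11,13-trien-20,7-olide
Conditions: BBr3, CH2Cl2, −78 → −10 °C; aq NaHCO3 work-up under argon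
Reagents that add atoms: none
Why: Lewis acid cleavage of the vicinal aryl methyl ethers through a cyclic catechol boronate; at low temperature the alkyl acetate and the lactone should react much more slowly than the ethers. No stereocentre is involved.

## Compound list

1 | 3-methylcyclohex-2-en-1-one | CC1=CC(=O)CCC1 | starting material
2 | 3-(trimethylsilyl)but-3-en-2-one | CC(=O)C(=C)[Si](C)(C)C | starting material
3 | lithium 3,3-dimethylcyclohex-1-en-1-olate | [Li+].[O-]C1=CC(C)(C)CCC1 | intermediate
4 | 3,3-dimethyl-2-[3-oxo-2-(trimethylsilyl)butyl]cyclohexan-1-one (racemic, diastereomer mixture) | CC(=O)C(CC1C(=O)CCCC1(C)C)[Si](C)(C)C | intermediate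
5 | 3,3-dimethyl-2-(3-oxobutyl)cyclohexan-1-one (racemic) | CC(=O)CCC1C(=O)CCCC1(C)C | intermediate
6 | rac-5,5-dimethyl-4,4a,5,6,7,8-hexahydronaphthalen-2(3H)-one | O=C1CCC2C(=C1)CCCC2(C)C | intermediate
7 | rac-(2R*,4aS*)-5,5-dimethyl-2,3,4,4a,5,6,7,8-octahydronaphthalen-2-ol (OH cis to H-4a; one enantiomer drawn) | O[C@@H]1CC[C@@H]2C(=C1)CCCC2(C)C | intermediate
8 | (2R,4aS)-5,5-dimethyl-2,3,4,4a,5,6,7,8-octahydronaphthalen-2-yl acetate | CC(=O)O[C@@H]1CC[C@@H]2C(=C1)CCCC2(C)C | intermediate
9 | (2R,4aS)-5,5-dimethyl-2,3,4,4a,5,6,7,8-octahydronaphthalen-2-ol | O[C@@H]1CC[C@@H]2C(=C1)CCCC2(C)C | intermediate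
10 | (4aS)-5,5-dimethyl-4,4a,5,6,7,8-hexahydronaphthalen-2(3H)-one | O=C1CC[C@@H]2C(=C1)CCCC2(C)C | intermediate
11 | lithium (4aS)-5,5-dimethyl-4,4a,5,6,7,8-hexahydronaphthalen-2-olate | [Li+].[O-]C1=CC[C@@H]2C(=C1)CCCC2(C)C | intermediate
12 | tert-butyl{[(4aS)-5,5-dimethyl-4,4a,5,6,7,8-hexahydronaphthalen-2-yl]oxy}dimethylsilane | CC(C)(C)[Si](C)(C)OC1=CC[C@@H]2C(=C1)CCCC2(C)C | intermediate
13 | 2,3-dimethoxyphenylacetic acid | COc1cccc(CC(=O)O)c1OC | starting material
14 | (4S)-4-benzyl-1,3-oxazolidin-2-one | O=C1N[C@@H](Cc2ccccc2)CO1 | starting material
15 | (2,3-dimethoxyphenyl)acetic pivalic anhydride | COc1cccc(CC(=O)OC(=O)C(C)(C)C)c1OC | intermediate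
16 | (4S)-4-benzyl-3-[2-(2,3-dimethoxyphenyl)acetyl]-1,3-oxazolidin-2-one | COc1cccc(CC(=O)N2[C@@H](Cc3ccccc3)COC2=O)c1OC | intermediate
17 | sodium (Z)-enolate of 16 | COc1cccc(/C=C(\[O-])N2[C@@H](Cc3ccccc3)COC2=O)c1OC.[Na+] | intermediate
18 | (4S)-4-benzyl-3-[(2S)-2-(2,3-dimethoxyphenyl)propanoyl]-1,3-oxazolidin-2-one | COc1cccc([C@H](C)C(=O)N2[C@@H](Cc3ccccc3)COC2=O)c1OC | intermediate
19 | (2S)-2-(2,3-dimethoxyphenyl)propan-1-ol | COc1cccc([C@H](C)CO)c1OC | intermediate
20 | tert-butyl{[(2S)-2-(2,3-dimethoxyphenyl)propyl]oxy}diphenylsilane | COc1cccc([C@H](C)CO[Si](c2ccccc2)(c2ccccc2)C(C)(C)C)c1OC | intermediate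
21 | aryllithium from 20, lithium at C9 (ortho to the C11 methoxy group) | [Li]c1ccc([C@H](C)CO[Si](c2ccccc2)(c2ccccc2)C(C)(C)C)c(OC)c1OC | intermediate
22 | lithium aryl(trimethoxy)borate from 21 | [Li+].CO[B-](OC)(OC)c1ccc([C@H](C)CO[Si](c2ccccc2)(c2ccccc2)C(C)(C)C)c(OC)c1OC | intermediate
23 | 4-[(2S)-1-{[tert-butyl(diphenyl)silyl]oxy}propan-2-yl]-2,3-dimethoxyphenol | Oc1ccc([C@H](C)CO[Si](c2ccccc2)(c2ccccc2)C(C)(C)C)c(OC)c1OC | intermediate
24 | 4-[(2S)-1-{[tert-butyl(diphenyl)silyl]oxy}propan-2-yl]-6-iodo-2,3-dimethoxyphenol | Oc1c(I)cc([C@H](C)CO[Si](c2ccccc2)(c2ccccc2)C(C)(C)C)c(OC)c1OC | intermediate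
25 | 4-[(2S)-1-{[tert-butyl(diphenyl)silyl]oxy}propan-2-yl]-6-iodo-2,3-dimethoxyphenyl trifluoromethanesulfonate (iodine on C8, triflate on C9) | CC(C)(C)[Si](c1ccccc1)(c1ccccc1)OC[C@@H](C)c1cc(I)c(OS(=O)(=O)C(F)(F)F)c(OC)c1OC | intermediate
26 | 2-lithioaryl triflate from 25 (lithium on C8) | CC(C)(C)[Si](c1ccccc1)(c1ccccc1)OC[C@@H](C)c1cc([Li])c(OS(=O)(=O)C(F)(F)F)c(OC)c1OC | intermediate
27 | aryne (C8≡C9) bearing the C11/C12 methoxy groups and the (S)-silyloxypropyl side chain | COC1=C(OC)C(=CC#C1)[C@H](C)CO[Si](c1ccccc1)(c1ccccc1)C(C)(C)C | intermediate
28 | benzobicyclo[2.2.2]octadiene adduct: abietatriene skeleton with C7 and C10 bridged by C21(OTBS)=C20H, 11,12-dimethoxy, 16-OTBDPS, H-5 anti to C20 | CC(C)(C)[Si](c1ccccc1)(c1ccccc1)OC[C@@H](C)c1cc2c(c(OC)c1OC)[C@@]13CCCC(C)(C)[C@@H]1C[C@@H]2C(O[Si](C)(C)C(C)(C)C)=C3 | intermediate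
29 | C20 methoxy hydroperoxide, C21 tert-butyldimethylsilyl ester from 28 | CC(C)(C)[Si](c1ccccc1)(c1ccccc1)OC[C@@H](C)c1cc2c(c(OC)c1OC)[C@@]1(C(OC)OO)CCCC(C)(C)[C@@H]1C[C@@H]2C(=O)O[Si](C)(C)C(C)(C)C | intermediate
30 | aldehyde acid: C20 aldehyde on C10 and C21 carboxylic acid on C7 (cis), 11,12-dimethoxy, 16-OTBDPS | CC(C)(C)[Si](c1ccccc1)(c1ccccc1)OC[C@@H](C)c1cc2c(c(OC)c1OC)[C@@]1(C=O)CCCC(C)(C)[C@@H]1C[C@@H]2C(=O)O | intermediate
31 | 7-acetoxy C20 aldehyde (both C7 epimers), 11,12-dimethoxy, 16-OTBDPS | CC(C)(C)[Si](c1ccccc1)(c1ccccc1)OC[C@@H](C)c1cc2c(c(OC)c1OC)[C@@]1(C=O)CCCC(C)(C)[C@@H]1CC2OC(C)=O | intermediate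
32 | lactol: 7,20-epoxy-20-hydroxy compound (C20 anomers), 11,12-dimethoxy, 16-OTBDPS | CC(C)(C)[Si](c1ccccc1)(c1ccccc1)OC[C@@H](C)c1cc2c(c(OC)c1OC)[C@@]13CCCC(C)(C)[C@@H]1C[C@@H]2OC3O | intermediate
33 | 11,12-dimethoxy-16-[tert-butyl(diphenyl)silyl]oxyabieta-8,11,13-trien-20,7-olide (stereocentres as in 36) | CC(C)(C)[Si](c1ccccc1)(c1ccccc1)OC[C@@H](C)c1cc2c(c(OC)c1OC)[C@@]13CCCC(C)(C)[C@@H]1C[C@@H]2OC3=O | intermediate
34 | 16-hydroxy-11,12-dimethoxyabieta-8,11,13-trien-20,7-olide | OC[C@@H](C)c1cc2c(c(OC)c1OC)[C@@]13CCCC(C)(C)[C@@H]1C[C@@H]2OC3=O | intermediate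
35 | 16-acetoxy-11,12-dimethoxyabieta-8,11,13-trien-20,7-olide | CC(=O)OC[C@@H](C)c1cc2c(c(OC)c1OC)[C@@]13CCCC(C)(C)[C@@H]1C[C@@H]2OC3=O | intermediate
36 | (5S,7S,10R,15S)-16-acetoxy-11,12-dihydroxyabieta-8,11,13-trien-20,7-olide | CC(=O)OC[C@@H](C)c1cc2c(c(O)c1O)[C@@]13CCCC(C)(C)[C@@H]1C[C@@H]2OC3=O | target

## Step count and risks

Total step count: 20. Longest linear sequence: 14 steps (13 to 36, steps 7–20); the diene branch (steps 1–6) joins in step 14.

**Step 14 (key step).** The aryne may be consumed by competing processes: an ene reaction with the allylic hydrogens at C1 and C6 of 12, [2+2] addition across the enol ether, or addition of n-BuLi. Regio- or facial selectivity may also erode, because the fully substituted terminus C10 has to bond next to the C11 methoxy group. Fallback, from 12 and 25 back to 28, forming the same two bonds one after the other: palladium-catalysed α-arylation of the tin enolate released from 12 by Bu3SnF (Pd2(dba)3, P(t-Bu)3, toluene, 80 °C) should engage only the C8–I bond of 25 and give the C7-arylated enone F1. An intramolecular reductive Heck (conjugate) arylation of the enone by the C9 triflate (Pd(OAc)2, PPh3, HCO2Na, DMF, 80 °C) would then form C9–C10 and give the bridged ketone F2. This ketone can enolise only away from the bridgehead, so TBSOTf and Et3N return 28.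

**Step 16.** The C7 cation may be diverted instead of funnelled into the bridge, through elimination to the C6=C7 styrene that does not re-enter, oxidation of the electron-rich arene by tetravalent lead, or partial loss of the silyl ether in the acidic stage. Fallback, from 30 back to 33: the acid is converted into its Barton ester F3 (2-mercaptopyridine N-oxide, DCC), and photolysis with t-BuSH removes the carboxyl reductively to give the C7-methylene aldehyde F4. Pinnick oxidation (NaClO2, NaH2PO4, 2-methyl-2-butene) gives the C20 acid F5. DDQ in wet CH2Cl2 then abstracts hydride from C7, para to the C12 methoxy group, and the carboxyl closes directly to 33.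

**Step 3.** The lipase may discriminate the enantiomers poorly, because the carbinol is flanked by a methylene and a trisubstituted alkene of similar size and the second stereocentre is remote; this would cap the enantiomeric purity of 12 and of everything after it. Fallback, from 7 back to 9: esterification with (S)-2-methoxy-2-phenylacetic acid (DCC, DMAP) gives two diastereomeric esters that are separated by chromatography or crystallisation; the (2R,4aS)-configured ester F6 is methanolysed (K2CO3, MeOH) to 9.

**Step 20.** The acetate may be cleaved or the benzylic lactone opened at C7 by the boron halide before both methyl ethers are gone. Fallback, from 34 back to 36, with the order of the last two operations reversed: BBr3 demethylation of 34 gives the catechol alcohol F7, and lipase-catalysed acetylation (Candida antarctica lipase B, vinyl acetate, t-BuOMe) then acylates the primary aliphatic hydroxyl and leaves the phenols free.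

## Further compounds

F1 | step 14 | (4aS)-3-aryl-5,5-dimethyl-4,4a,5,6,7,8-hexahydronaphthalen-2(3H)-one, aryl bonded through C8 and keeping the C9 triflate (C7 epimers) | O=C1C(C[C@@H]2C(=C1)CCCC2(C)C)c1cc([C@H](C)CO[Si](c2ccccc2)(c2ccccc2)C(C)(C)C)c(OC)c(OC)c1OS(=O)(=O)C(F)(F)F
F2 | step 14 | bridged ketone corresponding to 28 (C21 ketone, C20 methylene) | CC(C)(C)[Si](c1ccccc1)(c1ccccc1)OC[C@@H](C)c1cc2c(c(OC)c1OC)[C@@]13CCCC(C)(C)[C@@H]1C[C@@H]2C(=O)C3
F3 | step 16 | Barton ester of 30 (2-thioxopyridin-1(2H)-yl ester of the C21 acid) | CC(C)(C)[Si](c1ccccc1)(c1ccccc1)OC[C@@H](C)c1cc2c(c(OC)c1OC)[C@@]1(C=O)CCCC(C)(C)[C@@H]1C[C@@H]2C(=O)On1ccccc1=S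
F4 | step 16 | C20 aldehyde with C7 methylene, 11,12-dimethoxy, 16-OTBDPS | CC(C)(C)[Si](c1ccccc1)(c1ccccc1)OC[C@@H](C)c1cc2c(c(OC)c1OC)[C@@]1(C=O)CCCC(C)(C)[C@@H]1CC2
F5 | step 16 | C20 carboxylic acid with C7 methylene, 11,12-dimethoxy, 16-OTBDPS | CC(C)(C)[Si](c1ccccc1)(c1ccccc1)OC[C@@H](C)c1cc2c(c(OC)c1OC)[C@@]1(C(=O)O)CCCC(C)(C)[C@@H]1CC2
F6 | step 3 | (2R,4aS)-5,5-dimethyl-2,3,4,4a,5,6,7,8-octahydronaphthalen-2-yl (2S)-2-methoxy-2-phenylacetate | CO[C@H](C(=O)O[C@@H]1CC[C@@H]2C(=C1)CCCC2(C)C)c1ccccc1
F7 | step 20 | 11,12,16-trihydroxyabieta-8,11,13-trien-20,7-olide | OC[C@@H](C)c1cc2c(c(O)c1O)[C@@]13CCCC(C)(C)[C@@H]1C[C@@H]2OC3=O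
A1 | alternative 1 | 11,12-di-O-methyl ether of the target (identical with 35) | CC(=O)OC[C@@H](C)c1cc2c(c(OC)c1OC)[C@@]13CCCC(C)(C)[C@@H]1C[C@@H]2OC3=O
A2 | alternative 1 | 2-aryl-6,6-dimethyloct-7-enoic acid with an ortho-formyl group on the arene (C10 epimers) | C=CC(C)(C)CCCC(C(=O)O)c1c(C=O)cc([C@H](C)COC(C)=O)c(OC)c1OC
A3 | alternative 1 | 2-benzopyran-3-one with the tethered alkene on C10 | O=C1OC=C2C=C([C@H](C)COC(C)=O)C(OC)=C(OC)C2=C1CCCC(C)(C)C=C
A4 | alternative 2 | 1-allyl-2-(2-methylbut-3-en-2-yl)-1,2-dihydronaphthalene-1-carboxylic acid with C5 and C10 set | CC(C)(C)[Si](C)(C)OC[C@@H](C)c1cc2c(c(OC)c1OC)[C@](CC=C)(C(=O)O)[C@H](C(C)(C)C=C)C=C2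
A5 | alternative 2 | 4-allyl-1-[(E)-3,3-dimethylpenta-1,4-dienyl]isochroman-3-one, C7 configured for the chirality transfer (C10 epimers) | C=CCC1C(=O)O[C@@H](/C=C/C(C)(C)C=C)c2cc([C@H](C)CO[Si](C)(C)C(C)(C)C)c(OC)c(OC)c12
A6 | alternative 3 | tricyclic enone ester with C3 ketone, C4=C5 and quaternary C10 | CC(C)(C)[Si](C)(C)OC[C@@H](C)c1cc2c(c(OC)c1OC)[C@@]1(C(=O)OC)CCC(=O)C=C1CC2
A7 | alternative 3 | methyl 2-oxo-1,2,3,4-tetrahydronaphthalene-1-carboxylate carrying the arene substituents | COC(=O)C1C(=O)CCc2cc([C@H](C)CO[Si](C)(C)C(C)(C)C)c(OC)c(OC)c12
A8 | alternative 3 | but-3-en-2-one | C=CC(C)=O
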